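**Plan**
1. Retrosynthesis: remove the fifteen benzyl ethers; cut the interflavan bond C4 (upper ring C)–C8 (lower ring A); cut both gallate ester bonds; then open the lower pyran ring C at two bonds at once, C3–C4 and O1–C8a, which leaves a ring B aryl ketone and a ring A benzylic bromide.
2. Forward: ring A piece 4 (benzylic C4 bromide, aryl C8a bromide) and ring B ketone 7 (C2 carbonyl, C3 silyloxy) are joined in one pot to close lower ring C as a 4H-chromene. Desilylation gives the flavan-3-one, then reduction and galloylation. The upper unit comes from (−)-epicatechin; 4→8 coupling and hydrogenolysis finish the route.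
3. Enabling feature: in lower ring A the oxygens at C5 and C7 are ortho/para to C4a, so the C4 benzylic bromide is a strong SN2 electrophile, and meta to C8a, so the C8a–Br bond stays open to copper. O1–C2–C3 of ketone 7 is a 1,3-C,O-dinucleophile with a single enolizable site, C3, which already carries the later gallate oxygen.
4. Stereochemistry: lower C2 and C3 are set together by a catalyst-controlled dynamic kinetic hydrogenation of the racemic flavan-3-one (cis by substrate control). Upper C2 and C3 are bought with (−)-epicatechin, and upper C4 is relayed from them (attack trans to the 3-O-galloyl group).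

Key step: step 6

Remark: compounds 1, 5, 12 and 14 are taken as catalogue compounds. The antipode of the ruthenium catalyst in step 8 is assigned by analogy with 2-arylcycloalkanones and would be exchanged for its mirror image if a test reduction showed the opposite sense.

**Step 1**
Reactants: 1 1,3-bis(benzyloxy)-5-bromobenzene
Product: 2 2,4-bis(benzyloxy)-6-bromobenzaldehyde
Conditions: POCl3, DMF, 0 to 70 °C; then H2O
Reagents that add atoms: N,N-dimethylformamide CN(C)C=O; water O
Why: Vilsmeier–Haack formylation should occur at the ring carbon ortho to bromine and para to one benzyloxy group, which is less hindered than the site between the two ethers.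

**Step 2**
Reactants: 2 2,4-bis(benzyloxy)-6-bromobenzaldehyde
Product: 3 [2,4-bis(benzyloxy)-6-bromophenyl]methanol
Conditions: NaBH4, THF/MeOH, 0 °C
Reagents that add atoms: none
Why: Borohydride reduction of an aryl aldehyde leaves the aryl bromide and benzyl ethers untouched.

**Step 3**
Reactants: 3 [2,4-bis(benzyloxy)-6-bromophenyl]methanol
Product: 4 1,5-bis(benzyloxy)-3-bromo-2-(bromomethyl)benzene
Conditions: PBr3, CH2Cl2, 0 °C; crude bromide used at once
Reagents that add atoms: phosphorus tribromide BrP(Br)Br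
Why: Substitution of the electron-rich benzylic alcohol with PBr3 is fast at low temperature, and the labile bromide is carried forward without chromatography.

**Step 4**
Reactants: 5 3,4,5-tris(benzyloxy)benzaldehyde
Product: 6 2-hydroxy-1-[3,4,5-tris(benzyloxy)phenyl]ethan-1-one
Conditions: (CH2O)n, 3-benzyl-5-(2-hydroxyethyl)-4-methylthiazolium chloride (cat.), i-Pr2NEt (cat.), THF, 60 °C
Reagents that add atoms: paraformaldehyde (as formaldehyde) C=O
Why: N-heterocyclic-carbene-catalysed cross-acyloin reaction (hydroxymethylation), in which the Breslow intermediate of the aryl aldehyde adds to formaldehyde and excess formaldehyde suppresses homo-benzoin formation.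

**Step 5**
Reactants: 6 2-hydroxy-1-[3,4,5-tris(benzyloxy)phenyl]ethan-1-one
Product: 7 2-[(triisopropylsilyl)oxy]-1-[3,4,5-tris(benzyloxy)phenyl]ethan-1-one
Conditions: i-Pr3SiCl, imidazole, DMF, 0 °C to rt
Reagents that add atoms: chlorotriisopropylsilane CC(C)[Si](Cl)(C(C)C)C(C)C
Why: Standard silylation of a primary alcohol; the bulky silyl group is chosen because it resists O-to-O migration in the later enolate chemistry.

**Step 6**
Reactants: 7 2-[(triisopropylsilyl)oxy]-1-[3,4,5-tris(benzyloxy)phenyl]ethan-1-one; 4 1,5-bis(benzyloxy)-3-bromo-2-(bromomethyl)benzene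
Product: 9 5,7-bis(benzyloxy)-2-[3,4,5-tris(benzyloxy)phenyl]-3-[(triisopropylsilyl)oxy]-4H-chromene, via C-benzylated ketone 8 (not isolated)
Conditions: LiHMDS, THF, −78 °C; 4, −78 to 0 °C; solvent switched to DMF; CuI (cat.), 1,10-phenanthroline (cat.), Cs2CO3, 100 °C, one pot
Reagents that add atoms: none
Why: LiHMDS forms the lithium enolate of 7 at C3, its only enolizable carbon, and this displaces the benzylic bromide of 4 (SN2, new C3–C4 bond) to give 8; carbonate then regenerates the enolate of 8, and monovalent copper inserts into the C8a–Br bond and reductively eliminates the enolate oxygen onto C8a (Ullmann-type enolate O-arylation, new O1–C8a bond), so the sequence is a formal [3+3] annulation of a C,O-1,3-dinucleophile with a 1,3-dielectrophile. The closest known reaction type is the copper-catalysed domino C-benzylation/O-arylation of 1,3-dicarbonyl compounds with 2-bromobenzyl bromides to 4H-chromenes, together with copper- and palladium-catalysed O-arylation of simple ketone enolates to benzofurans. Lower ring C is closed as a six-membered ring by intramolecular C–O coupling at the aryl carbon C8a, with the C2=C3 enol double bond ending inside the ring. No stereocenter survives the step: the C3 center of 8 is planarized in 9, which is achiral, and C2 and C3 are set later in step 8. The step needs C- over O-alkylation (lithium enolate in THF with a soft benzylic bromide), monoalkylation (one equivalent of 4 at low temperature) and O- over C-arylation; the last is secured by the substrate, since C-arylation at C3 would close a four-membered ring and no other enolizable position exists. The bulky triisopropylsilyl group on O3 should not migrate between the two enediol oxygens, which keeps O3 from attacking C8a.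

**Step 7**
Reactants: 9 5,7-bis(benzyloxy)-2-[3,4,5-tris(benzyloxy)phenyl]-3-[(triisopropylsilyl)oxy]-4H-chromene
Product: 10 rac-5,7-bis(benzyloxy)-2-[3,4,5-tris(benzyloxy)phenyl]chroman-3-one
Conditions: Bu4NF, AcOH, THF, −20 to 0 °C, under argon
Reagents that add atoms: none
Why: Fluoride desilylation of the silyl enol ether releases the C3 enolate, which acetic acid protonates at C2 to give the ketone; strong acid is avoided because protonation at C3 would open ring C through the 2-aryl oxocarbenium ion.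

**Step 8**
Reactants: 10 rac-5,7-bis(benzyloxy)-2-[3,4,5-tris(benzyloxy)phenyl]chroman-3-one
Product: 11 (2R,3R)-5,7-bis(benzyloxy)-2-[3,4,5-tris(benzyloxy)phenyl]chroman-3-ol (penta-O-benzyl-(−)-epigallocatechin)
Conditions: RuCl2[(S)-xylbinap][(S)-daipen] (cat.), t-BuOK (cat.), H2 (10 atm), i-PrOH/THF, 25 °C
Reagents that add atoms: none
Why: Noyori-type asymmetric hydrogenation with dynamic kinetic resolution, as for racemic 2-arylcycloalkanones: the C2–H (benzylic, α to oxygen and to the ketone) should epimerize rapidly under base, the divalent ruthenium diphosphine/diamine catalyst should reduce the (2R)-ketone preferentially, and hydride delivery to the face opposite the 2-aryl group should give the 2,3-cis alcohol, so that C2 and C3 are set in one event.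

**Step 9**
Reactants: 11 (2R,3R)-5,7-bis(benzyloxy)-2-[3,4,5-tris(benzyloxy)phenyl]chroman-3-ol; 12 3,4,5-tris(benzyloxy)benzoic acid
Product: 13 (2R,3R)-5,7-bis(benzyloxy)-2-[3,4,5-tris(benzyloxy)phenyl]chroman-3-yl 3,4,5-tris(benzyloxy)benzoate (octa-O-benzyl-(−)-epigallocatechin gallate)
Conditions: DCC, DMAP, CH2Cl2, rt
Reagents that add atoms: none
Why: Steglich esterification acylates the secondary alcohol without touching C2 or C3, so the cis configuration is retained.

**Step 10**
Reactants: 14 (−)-epicatechin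
Product: 15 5,7,3',4'-tetra-O-benzyl-(−)-epicatechin
Conditions: BnBr, K2CO3, DMF, 0 °C to rt
Reagents that add atoms: benzyl bromide BrCc1ccccc1
Why: Williamson etherification of the four phenols; carbonate is too weak a base to alkylate the secondary 3-OH.

**Step 11**
Reactants: 15 5,7,3',4'-tetra-O-benzyl-(−)-epicatechin
Product: 16 (2R,3R,4S)-4-(2-ethoxyethoxy)-5,7,3',4'-tetra-O-benzylepicatechin (4β-alkoxy)
Conditions: DDQ, 2-ethoxyethanol, CH2Cl2, rt
Reagents that add atoms: 2-ethoxyethanol CCOCCO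
Why: DDQ benzylic oxidation abstracts hydride from C4, and the cation stabilized by the ring A oxygens is trapped by the alcohol trans to the 3-OH.

**Step 12**
Reactants: 16 (2R,3R,4S)-4-(2-ethoxyethoxy)-5,7,3',4'-tetra-O-benzylepicatechin; 12 3,4,5-tris(benzyloxy)benzoic acid
Product: 17 (2R,3R,4S)-4-(2-ethoxyethoxy)-5,7,3',4'-tetra-O-benzylepicatechin 3-O-[3,4,5-tris(benzyloxy)benzoate]
Conditions: DCC, DMAP, CH2Cl2, rt
Reagents that add atoms: none
Why: Steglich esterification of the 3-OH; the C4 acetal-type ether is stable to these neutral conditions.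

**Step 13**
Reactants: 17 (2R,3R,4S)-4-(2-ethoxyethoxy)-5,7,3',4'-tetra-O-benzylepicatechin 3-O-[3,4,5-tris(benzyloxy)benzoate]; 13 octa-O-benzyl-(−)-epigallocatechin gallate (3 equiv, excess recovered)
Product: 18 pentadeca-O-benzyl epicatechin 3-O-gallate-(4β→8)-epigallocatechin 3-O-gallate, upper unit (2R,3R,4R), lower unit (2R,3R)
Conditions: TMSOTf (cat.), CH2Cl2, −78 to −30 °C
Reagents that add atoms: none
Why: Lewis-acid-promoted Friedel–Crafts-type coupling: the C4 cation of 17, bridged by the 3-O-galloyl group, should be attacked by the more nucleophilic C8 of 13 from the face trans to the ester and to the 2-aryl group, which sets upper C4 as R by substrate control.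

**Step 14**
Reactants: 18 pentadeca-O-benzyl epicatechin 3-O-gallate-(4β→8)-epigallocatechin 3-O-gallate
Product: 19 (−)-epicatechin 3-O-gallate-(4β→8)-(−)-epigallocatechin 3-O-gallate
Conditions: H2 (1 atm), Pd(OH)2/C, THF/MeOH/H2O, rt
Reagents that add atoms: none
Why: Catalytic hydrogenolysis removes all fifteen benzyl ethers under neutral conditions that should spare the gallate esters, the C2–O1 bonds and the interflavan bond.

**Compound list**
1 | 1,3-bis(benzyloxy)-5-bromobenzene | Brc1cc(OCc2ccccc2)cc(OCc2ccccc2)c1 | starting material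
2 | 2,4-bis(benzyloxy)-6-bromobenzaldehyde | O=Cc1c(Br)cc(OCc2ccccc2)cc1OCc1ccccc1 | intermediate
3 | [2,4-bis(benzyloxy)-6-bromophenyl]methanol | OCc1c(Br)cc(OCc2ccccc2)cc1OCc1ccccc1 | intermediate
4 | 1,5-bis(benzyloxy)-3-bromo-2-(bromomethyl)benzene | BrCc1c(Br)cc(OCc2ccccc2)cc1OCc1ccccc1 | intermediate
5 | 3,4,5-tris(benzyloxy)benzaldehyde | O=Cc1cc(OCc2ccccc2)c(OCc2ccccc2)c(OCc2ccccc2)c1 | starting material
6 | 2-hydroxy-1-[3,4,5-tris(benzyloxy)phenyl]ethan-1-one | O=C(CO)c1cc(OCc2ccccc2)c(OCc2ccccc2)c(OCc2ccccc2)c1 | intermediate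
7 | 2-[(triisopropylsilyl)oxy]-1-[3,4,5-tris(benzyloxy)phenyl]ethan-1-one | CC(C)[Si](OCC(=O)c1cc(OCc2ccccc2)c(OCc2ccccc2)c(OCc2ccccc2)c1)(C(C)C)C(C)C | intermediate
8 | rac-3-[2,4-bis(benzyloxy)-6-bromophenyl]-2-[(triisopropylsilyl)oxy]-1-[3,4,5-tris(benzyloxy)phenyl]propan-1-one | CC(C)[Si](OC(Cc1c(Br)cc(OCc2ccccc2)cc1OCc1ccccc1)C(=O)c1cc(OCc2ccccc2)c(OCc2ccccc2)c(OCc2ccccc2)c1)(C(C)C)C(C)C | intermediate
9 | 5,7-bis(benzyloxy)-2-[3,4,5-tris(benzyloxy)phenyl]-3-[(triisopropylsilyl)oxy]-4H-chromene | CC(C)[Si](OC1=C(c2cc(OCc3ccccc3)c(OCc3ccccc3)c(OCc3ccccc3)c2)Oc2cc(OCc3ccccc3)cc(OCc3ccccc3)c2C1)(C(C)C)C(C)C | intermediate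
10 | rac-5,7-bis(benzyloxy)-2-[3,4,5-tris(benzyloxy)phenyl]chroman-3-one | O=C1Cc2c(OCc3ccccc3)cc(OCc3ccccc3)cc2OC1c1cc(OCc2ccccc2)c(OCc2ccccc2)c(OCc2ccccc2)c1 | intermediate
11 | (2R,3R)-5,7-bis(benzyloxy)-2-[3,4,5-tris(benzyloxy)phenyl]chroman-3-ol | c1c(OCc3ccccc3)cc(OCc3ccccc3)c2c1O[C@H](c1cc(OCc3ccccc3)c(OCc3ccccc3)c(OCc3ccccc3)c1)[C@H](O)C2 | intermediate
12 | 3,4,5-tris(benzyloxy)benzoic acid | OC(=O)c1cc(OCc2ccccc2)c(OCc2ccccc2)c(OCc2ccccc2)c1 | starting material
13 | (2R,3R)-5,7-bis(benzyloxy)-2-[3,4,5-tris(benzyloxy)phenyl]chroman-3-yl 3,4,5-tris(benzyloxy)benzoate | c1c(OCc3ccccc3)cc(OCc3ccccc3)c2c1O[C@H](c1cc(OCc3ccccc3)c(OCc3ccccc3)c(OCc3ccccc3)c1)[C@H](OC(=O)c1cc(OCc3ccccc3)c(OCc3ccccc3)c(OCc3ccccc3)c1)C2 | intermediate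
14 | (−)-epicatechin, (2R,3R) | O[C@@H]1Cc2c(O)cc(O)cc2O[C@@H]1c1ccc(O)c(O)c1 | starting material
15 | 5,7,3',4'-tetra-O-benzyl-(−)-epicatechin | O[C@@H]1Cc2c(OCc3ccccc3)cc(OCc3ccccc3)cc2O[C@@H]1c1ccc(OCc2ccccc2)c(OCc2ccccc2)c1 | intermediate
16 | (2R,3R,4S)-4-(2-ethoxyethoxy)-5,7,3',4'-tetra-O-benzylepicatechin | O[C@@H]1[C@@H](OCCOCC)c2c(OCc3ccccc3)cc(OCc3ccccc3)cc2O[C@@H]1c1ccc(OCc2ccccc2)c(OCc2ccccc2)c1 | intermediate
17 | (2R,3R,4S)-4-(2-ethoxyethoxy)-5,7,3',4'-tetra-O-benzylepicatechin 3-O-[3,4,5-tris(benzyloxy)benzoate] | O=C(O[C@@H]1[C@@H](OCCOCC)c2c(OCc3ccccc3)cc(OCc3ccccc3)cc2O[C@@H]1c1ccc(OCc2ccccc2)c(OCc2ccccc2)c1)c1cc(OCc2ccccc2)c(OCc2ccccc2)c(OCc2ccccc2)c1 | intermediate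
18 | pentadeca-O-benzyl epicatechin 3-O-gallate-(4β→8)-epigallocatechin 3-O-gallate | O=C(O[C@@H]1[C@@H](c2c(OCc4ccccc4)cc(OCc4ccccc4)c3c2O[C@H](c2cc(OCc4ccccc4)c(OCc4ccccc4)c(OCc4ccccc4)c2)[C@H](OC(=O)c2cc(OCc4ccccc4)c(OCc4ccccc4)c(OCc4ccccc4)c2)C3)c2c(OCc4ccccc4)cc(OCc4ccccc4)cc2O[C@@H]1c1ccc(OCc4ccccc4)c(OCc4ccccc4)c1)c1cc(OCc4ccccc4)c(OCc4ccccc4)c(OCc4ccccc4)c1 | intermediate
19 | (−)-epicatechin 3-O-gallate-(4β→8)-(−)-epigallocatechin 3-O-gallate | O=C(O[C@@H]1[C@@H](c2c(O)cc(O)c3c2O[C@H](c2cc(O)c(O)c(O)c2)[C@H](OC(=O)c2cc(O)c(O)c(O)c2)C3)c2c(O)cc(O)cc2O[C@@H]1c1ccc(O)c(O)c1)c1cc(O)c(O)c(O)c1 | target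

**Step count**
Total: 14 steps. Longest linear sequence: 9 steps (1, 2, 3, 6, 7, 8, 9, 13, 14).

**Steps most likely to fail**

Step 6. The ring closure may stall or be diverted in the second stage: copper insertion into the hindered, electron-rich C8a–Br bond may be slow, protodebromination may compete, or silyl transfer between the enediol oxygens may lead to arylation through O3. The fallback separates the two bond formations and closes the ether from an alcohol instead of an enolate. It sets out from 8, isolated after the alkylation stage. NaBH4 reduction of the ketone should give 3-[2,4-bis(benzyloxy)-6-bromophenyl]-2-[(triisopropylsilyl)oxy]-1-[3,4,5-tris(benzyloxy)phenyl]propan-1-ol F1. Intramolecular aryl etherification of the secondary alcohol (Pd(OAc)2, 2-(di-tert-butylphosphino)-1,1'-binaphthyl, Cs2CO3, toluene, 80 °C) should give 5,7-bis(benzyloxy)-2-[3,4,5-tris(benzyloxy)phenyl]-3-[(triisopropylsilyl)oxy]chromane F2. Desilylation with Bu4NF should give 5,7-bis(benzyloxy)-2-[3,4,5-tris(benzyloxy)phenyl]chroman-3-ol F3 as a stereoisomer mixture, and Dess–Martin oxidation returns to the route at 10.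

Step 8. Epimerization at C2 may be slower than reduction, or the catalyst may discriminate poorly between the ketone enantiomers, which would erode enantiomeric and diastereomeric purity. The fallback resolves the lower unit through the enantiopure upper unit. It sets out from 10. Reduction with LiBH(s-Bu)3 in THF at −78 °C should give the racemic cis-alcohol, that is 11 together with (2S,3S)-5,7-bis(benzyloxy)-2-[3,4,5-tris(benzyloxy)phenyl]chroman-3-ol F4. Steglich esterification with 12 should give 13 together with (2S,3S)-5,7-bis(benzyloxy)-2-[3,4,5-tris(benzyloxy)phenyl]chroman-3-yl 3,4,5-tris(benzyloxy)benzoate F5. Coupling of this racemate with 17 under the conditions of step 13 should give 18 and the pentadeca-O-benzyl dimer with a (2S,3S) lower unit F6, which are diastereomers and should be separable by chromatography. The route is rejoined at 18.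

Step 13. The cation from 17 may ionize sluggishly because of the electron-withdrawing ester, attack its own ring A to give oligomers, or be captured in part at C6 of 13. The fallback couples the more reactive non-acylated partners and installs both gallates afterwards. It sets out from 16 and 11. TMSOTf-promoted coupling in CH2Cl2 at −78 °C should give nona-O-benzyl epicatechin-(4β→8)-epigallocatechin F7, and double Steglich esterification with 12 (DCC, DMAP) returns to the route at 18.

**Further compounds**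
F1 | step 6 | 3-[2,4-bis(benzyloxy)-6-bromophenyl]-2-[(triisopropylsilyl)oxy]-1-[3,4,5-tris(benzyloxy)phenyl]propan-1-ol (diastereomer mixture) | CC(C)[Si](OC(Cc1c(Br)cc(OCc2ccccc2)cc1OCc1ccccc1)C(O)c1cc(OCc2ccccc2)c(OCc2ccccc2)c(OCc2ccccc2)c1)(C(C)C)C(C)C
F2 | step 6 | 5,7-bis(benzyloxy)-2-[3,4,5-tris(benzyloxy)phenyl]-3-[(triisopropylsilyl)oxy]chromane (stereoisomer mixture) | CC(C)[Si](OC1Cc2c(OCc3ccccc3)cc(OCc3ccccc3)cc2OC1c1cc(OCc2ccccc2)c(OCc2ccccc2)c(OCc2ccccc2)c1)(C(C)C)C(C)C
F3 | step 6 | 5,7-bis(benzyloxy)-2-[3,4,5-tris(benzyloxy)phenyl]chroman-3-ol (stereoisomer mixture) | OC1Cc2c(OCc3ccccc3)cc(OCc3ccccc3)cc2OC1c1cc(OCc2ccccc2)c(OCc2ccccc2)c(OCc2ccccc2)c1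
F4 | step 8 | (2S,3S)-5,7-bis(benzyloxy)-2-[3,4,5-tris(benzyloxy)phenyl]chroman-3-ol | c1c(OCc3ccccc3)cc(OCc3ccccc3)c2c1O[C@@H](c1cc(OCc3ccccc3)c(OCc3ccccc3)c(OCc3ccccc3)c1)[C@@H](O)C2
F5 | step 8 | (2S,3S)-5,7-bis(benzyloxy)-2-[3,4,5-tris(benzyloxy)phenyl]chroman-3-yl 3,4,5-tris(benzyloxy)benzoate | c1c(OCc3ccccc3)cc(OCc3ccccc3)c2c1O[C@@H](c1cc(OCc3ccccc3)c(OCc3ccccc3)c(OCc3ccccc3)c1)[C@@H](OC(=O)c1cc(OCc3ccccc3)c(OCc3ccccc3)c(OCc3ccccc3)c1)C2
F6 | step 8 | pentadeca-O-benzyl dimer with upper unit (2R,3R,4R) and lower unit (2S,3S) | O=C(O[C@@H]1[C@@H](c2c(OCc4ccccc4)cc(OCc4ccccc4)c3c2O[C@@H](c2cc(OCc4ccccc4)c(OCc4ccccc4)c(OCc4ccccc4)c2)[C@@H](OC(=O)c2cc(OCc4ccccc4)c(OCc4ccccc4)c(OCc4ccccc4)c2)C3)c2c(OCc4ccccc4)cc(OCc4ccccc4)cc2O[C@@H]1c1ccc(OCc4ccccc4)c(OCc4ccccc4)c1)c1cc(OCc4ccccc4)c(OCc4ccccc4)c(OCc4ccccc4)c1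
F7 | step 13 | nona-O-benzyl epicatechin-(4β→8)-epigallocatechin | O[C@@H]1[C@@H](c2c(OCc4ccccc4)cc(OCc4ccccc4)c3c2O[C@H](c2cc(OCc4ccccc4)c(OCc4ccccc4)c(OCc4ccccc4)c2)[C@H](O)C3)c2c(OCc4ccccc4)cc(OCc4ccccc4)cc2O[C@@H]1c1ccc(OCc4ccccc4)c(OCc4ccccc4)c1
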